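**Retrosynthetic overview**
- The C11–O aryl ether is cut last, giving a neopentyl triflate and isofraxidin. The axial C8 methyl is traced back through a silicon tether on O11 and a C7=C8 alkene to an equatorial C8 hydroxyl.
- The strategy rests on one feature. Quaternary C9 (axial CH3, equatorial C11H2O) sits next to the trans C10(H)–C5(CH3) fusion of rings B and A, and ring A carries the C3 ketone beside the C4 methyl. These atoms correspond to an oxirane carbon, an (E)-alkene and an enol carbon of an open chain.
- The key disconnections are C9–C10 and C4–C5. A Lewis acid opens the C8–C9 oxirane, ring B closes first, ring A closes second, and the enol silane ends the cascade as the C3 ketone.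
- The chain comes from geraniol (C1, C5–C11 and two methyls), dimethyl malonate (C2, C3) and vinylmagnesium bromide (C4 and its methyl). A Sharpless epoxidation is the only source of absolute configuration.

Key step: step 10

Numbering: target numbering is used. Ring A is C1–C5 and C10, ring B is C5–C10, and C11 is the CH2O carbon on C9. β is the face of H10 and α is the face of the C5 methyl.

Remark on the chemistry: the C8 methyl is delivered from O11 through a silicon tether. Opening a C7–C8 cyclopropane with H2 over PtO2 would also reduce the C3 ketone and would have to choose between two similar CH2–CH bonds, so it serves only as a fallback.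

Assumption: the silyl group released at C3 in step 10 ends on O8 (compound 14). Any material that ends as the aluminium alkoxide gives 15 in the same work-up.

**Step 1**
Reactants: 1 geraniol
Product: 2 geranyl bromide
Conditions: PBr3 (0.4 equiv), Et2O, −10 to 0 °C
Reagents that add atoms: phosphorus tribromide BrP(Br)Br
Why: Bromination of a primary allylic alcohol with PBr3 (SN2 on the phosphite ester) should proceed at low temperature without allylic shift, so the (E)-C5=C10 alkene is kept.

**Step 2**
Reactants: 2 geranyl bromide; 3 dimethyl malonate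
Product: 4 dimethyl 2-[(2E)-3,7-dimethylocta-2,6-dien-1-yl]malonate
Conditions: NaH, 3 (1.5 equiv), THF, 0 °C to rt
Reagents that add atoms: none
Why: Malonic ester alkylation: the soft sodium enolate attacks the primary allylic bromide in an SN2 manner at C1, and the excess of 3 holds back double alkylation.

**Step 3**
Reactants: 4 dimethyl 2-geranylmalonate
Product: 5 methyl (4E)-5,9-dimethyldeca-4,8-dienoate
Conditions: LiCl, H2O, DMSO, 150 °C
Reagents that add atoms: none
Why: Krapcho demethoxycarbonylation removes one ester through chloride attack on its methyl group and loss of CO2 under neutral conditions that leave both trisubstituted alkenes in place.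

**Step 4**
Reactants: 5 methyl (4E)-5,9-dimethyldeca-4,8-dienoate
Product: 6 (4E)-N-methoxy-N,5,9-trimethyldeca-4,8-dienamide
Conditions: MeNH(OMe)·HCl, iPrMgCl, THF, −20 to 0 °C
Reagents that add atoms: N,O-dimethylhydroxylamine hydrochloride CNOC.Cl
Why: Weinreb amide synthesis by aminolysis of the ester with the magnesium amide made in the flask, placed here so that this strongly basic step is over before the oxirane exists.

**Step 5**
Reactants: 6 (4E)-N-methoxy-N,5,9-trimethyldeca-4,8-dienamide
Product: 8 (4E,8E)-10-hydroxy-N-methoxy-N,5,9-trimethyldeca-4,8-dienamide, via C10 enal 7 (not isolated)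
Conditions: SeO2 (cat.), t-BuOOH, salicylic acid (cat.), CH2Cl2, 0 °C to rt; then NaBH4, MeOH, 0 °C
Reagents that add atoms: tert-butyl hydroperoxide CC(C)(C)OO (terminal oxygen source); selenium dioxide O=[Se]=O (oxygen carrier)
Why: Riley allylic oxidation in its catalytic SeO2/t-BuOOH form (ene reaction, then [2,3]-sigmatropic shift) should attack the more exposed terminal isopropylidene group and there the methyl trans to the chain, which gives the (E)-allylic alcohol, while NaBH4 brings over-oxidised enal 7 back to 8.

**Step 6**
Reactants: 8 (4E,8E)-10-hydroxy-N-methoxy-N,5,9-trimethyldeca-4,8-dienamide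
Product: 9 (4E,8S,9S)-8,9-epoxy-10-hydroxy-N-methoxy-N,5,9-trimethyldec-4-enamide
Conditions: Ti(OiPr)4 (cat.), L-(+)-diethyl tartrate (cat.), anhydrous t-BuOOH, 4 Å sieves, CH2Cl2, −25 °C
Reagents that add atoms: tert-butyl hydroperoxide CC(C)(C)OO
Why: Sharpless asymmetric epoxidation touches only the alkene of the allylic alcohol, and L-(+)-tartrate should give the (8S,9S)-oxirane, the sense known for (E)-2-methylalk-2-en-1-ols, which sets C8 and C9 and with them the absolute configuration of the route.

**Step 7**
Reactants: 9 epoxy alcohol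
Product: 10 (4E,8S,9S)-10-(tert-butyldiphenylsilyloxy)-8,9-epoxy-N-methoxy-N,5,9-trimethyldec-4-enamide
Conditions: TBDPSCl, imidazole, CH2Cl2, 0 °C to rt
Reagents that add atoms: tert-butyl(chloro)diphenylsilane CC(C)(C)[Si](Cl)(c1ccccc1)c1ccccc1
Why: Silyl ether formation at the primary alcohol; the bulky and weakly basic TBDPS ether is chosen because it withstands the Grignard reagent, MeAlCl2 and acid and keeps O11 from chelating or attacking in step 10.

**Step 8**
Reactants: 10 silylated epoxy Weinreb amide; 11 vinylmagnesium bromide
Product: 12 (6E,10S,11S)-12-(tert-butyldiphenylsilyloxy)-10,11-epoxy-7,11-dimethyldodeca-1,6-dien-3-one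
Conditions: THF, −78 to −10 °C; poured into cold aq NH4Cl
Reagents that add atoms: none
Why: Weinreb ketone synthesis stops after one addition, a trisubstituted oxirane is inert to the Grignard reagent below 0 °C, and pouring into cold buffer limits conjugate addition of the released amine to the vinyl ketone.

**Step 9**
Reactants: 12 epoxy vinyl ketone
Product: 13 (2Z,6E,10S,11S)-12-(tert-butyldiphenylsilyloxy)-10,11-epoxy-7,11-dimethyl-3-(triethylsilyloxy)dodeca-2,6-diene
Conditions: Et3SiH, RhCl(PPh3)3 (cat.), benzene, 50 °C; filtration through Et3N-washed silica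
Reagents that add atoms: triethylsilane CC[SiH](CC)CC
Why: Rhodium-catalysed 1,4-hydrosilylation of the s-cis vinyl ketone fixes the enol double bond between C3 and C4, which deprotonation of an ethyl ketone with two CH2 flanks could not do, and should give the (Z)-isomer, while the isolated alkene and the oxirane are not touched.

**Step 10**
Reactants: 13 (E)-alkene epoxide bearing the (Z)-enol silane
Product: 15 (4R,5S,8S,9R,10R)-9-(tert-butyldiphenylsilyloxymethyl)-8-hydroxy-4,5,9-trimethyl-trans-decalin-3-one, via C8 triethylsilyl ether 14 (not isolated)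
Conditions: MeAlCl2 (1.5 equiv), CH2Cl2, −90 to −78 °C; Et3N–MeOH quench; then 1 M HCl, THF, rt
Reagents that add atoms: none
Why: MeAlCl2 binds the oxirane oxygen, the C9–O bond stretches at the fully substituted carbon while C10 of the (E)-alkene attacks from the rear, the charge building at C5 is taken by enol carbon C4, and the silyl group leaves the oxocarbenium ion for O8 (14), which the acid work-up frees. The closest known reaction type is the Lewis-acid epoxy-polyene cyclization ended by a silyl enol ether, and only the C11 oxygen on the initiating carbon is unusual. Ring B closes first in a 6-endo mode (endo for the oxirane and for the C5=C10 alkene, chair), and ring A closes second, again 6-endo with the C3=C4 enol bond inside the new ring (chair). C9 is set by inversion of the (S)-oxirane carbon, so the methyl cis to the chain ends axial and C11H2O equatorial; C10 and C5 are set by anti addition across the (E)-alkene in the chair that keeps O8 equatorial, which puts H10 and the C5 methyl trans; C4 is set by the (Z)-enol geometry, which places its methyl equatorial, the epimer that enolisation also favours. The step needs C9–O rather than C8–O cleavage and cyclization faster than hydride shift or proton loss: the tertiary against secondary carbon secures the first, and the bulky, weakly basic TBDPS ether (no chelate, no participation of O11), the low temperature and the very nucleophilic terminator secure the second.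

**Step 11**
Reactants: 15 8-hydroxy decalin ketone
Product: 16 (4R,5S,8S,9R,10R)-9-(tert-butyldiphenylsilyloxymethyl)-4,5,9-trimethyl-3-oxo-trans-decalin-8-yl methanesulfonate
Conditions: MsCl, Et3N, CH2Cl2, 0 °C
Reagents that add atoms: methanesulfonyl chloride CS(=O)(=O)Cl
Why: Mesylation of the equatorial C8 alcohol (sulfonate ester formation) takes place at oxygen, so C8 keeps its configuration and the ketone and the silyl ether are not affected.

**Step 12**
Reactants: 16 equatorial C8 mesylate
Product: 18 (4R,5S,9R,10R)-9-(tert-butyldiphenylsilyloxymethyl)-4,5,9-trimethyl-trans-octal-7-en-3-one (C7=C8), via axial C8 bromide 17 (not isolated)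
Conditions: LiBr, Li2CO3, DMF, 130 °C
Reagents that add atoms: none
Why: Dehydrosulfonyloxylation in a buffered, non-ionising medium: bromide inverts C8 to axial bromide 17, whose C–Br bond is anti to axial H7 so that E2 loss of HBr follows, C9 has no hydrogen so that only the C7=C8 alkene can form, and the ring contraction that ionising conditions cause in equatorial neopentyl sulfonates is avoided, as in the conversion of 3β-sulfonates of 4,4-dimethyl terpenoids into 2-enes.

**Step 13**
Reactants: 18 silylated octalone
Product: 19 (4R,5S,9R,10R)-9-(hydroxymethyl)-4,5,9-trimethyl-trans-octal-7-en-3-one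
Conditions: TBAF, THF, rt to 45 °C
Reagents that add atoms: none
Why: Fluoride cleavage of the silyl ether frees O11, the anchor for the next carbon, and neither the alkene nor the ketone reacts.

**Step 14**
Reactants: 19 homoallylic alcohol
Product: 20 (bromomethyl)dimethylsilyl ether of 19
Conditions: BrCH2SiMe2Cl, Et3N, DMAP (cat.), CH2Cl2, 0 °C
Reagents that add atoms: (bromomethyl)chlorodimethylsilane C[Si](C)(Cl)CBr
Why: Silylation of the primary neopentyl alcohol with the chlorosilane installs the (bromomethyl)dimethylsilyl tether of the Nishiyama–Stork method under conditions too mild to enolise the ketone.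

**Step 15**
Reactants: 20 (bromomethyl)dimethylsilyl ether
Product: 21 tricyclic oxasilinane (ring O11–SiMe2–CH2–C8–C9–C11 cis-fused to ring B; C8–CH2 bond axial and β)
Conditions: Bu3SnH (slow addition), AIBN (cat.), benzene (0.01 M), reflux
Reagents that add atoms: none
Why: Nishiyama–Stork silicon-tethered radical cyclization: the α-silyl radical adds 6-exo to C8, and the new C8 stereocenter is set by the tether from β-oriented C11, by the pseudo-axial α-methyl on C9 that shields the other face and by the preference for axial bond formation, so that the C8–CH2 bond is axial and β, after which the C7 radical takes hydrogen from the stannane.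

**Step 16**
Reactants: 21 tricyclic oxasilinane
Product: 22 (4R,5S,8R,9R,10R)-9-(hydroxymethyl)-4,5,8,9-tetramethyl-trans-decalin-3-one
Conditions: TBAF (excess), wet DMF, 75 °C
Reagents that add atoms: none
Why: Fluoride-induced protodesilylation of the cyclic alkoxysilane (Stork reductive methylation) turns C8–CH2–Si into C8–CH3 and frees O11 without touching the C8–C bond, so the axial β configuration is kept, and C4 can only settle in its favoured equatorial form.

**Step 17**
Reactants: 22 keto alcohol
Product: 23 [(4R,5S,8R,9R,10R)-4,5,8,9-tetramethyl-3-oxo-trans-decalin-9-yl]methyl trifluoromethanesulfonate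
Conditions: Tf2O, pyridine, CH2Cl2, −40 to 0 °C
Reagents that add atoms: trifluoromethanesulfonic anhydride O=S(=O)(OS(=O)(=O)C(F)(F)F)C(F)(F)F
Why: Triflate ester formation at the primary alcohol at low temperature; a neopentyl triflate has no β-hydrogen to lose and can be handled, and the hindered ketone does not form an enol triflate with pyridine as base.

**Step 18**
Reactants: 23 neopentyl triflate; 24 isofraxidin
Product: 25 7-{[(1R,2R,4aS,5R,8aR)-1,2,4a,5-tetramethyl-6-oxodecahydronaphthalen-1-yl]methoxy}-6,8-dimethoxy-2H-chromen-2-one (CNP0225022.1)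
Conditions: Cs2CO3, DMF, rt to 50 °C
Reagents that add atoms: none
Why: Williamson-type O-alkylation: triflate is a leaving group good enough for SN2 at a neopentyl carbon, the caesium phenoxide in a dipolar aprotic solvent is a good nucleophile and a poor base, and C11 is not stereogenic, so no stereocenter is touched.

**Compound list**
1 | geraniol | CC(C)=CCC/C(C)=C/CO | starting material
2 | geranyl bromide | CC(C)=CCC/C(C)=C/CBr | intermediate
3 | dimethyl malonate | COC(=O)CC(=O)OC | starting material
4 | dimethyl 2-[(2E)-3,7-dimethylocta-2,6-dien-1-yl]malonate | CC(C)=CCC/C(C)=C/CC(C(=O)OC)C(=O)OC | intermediate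
5 | methyl (4E)-5,9-dimethyldeca-4,8-dienoate | CC(C)=CCC/C(C)=C/CCC(=O)OC | intermediate
6 | (4E)-N-methoxy-N,5,9-trimethyldeca-4,8-dienamide | CC(C)=CCC/C(C)=C/CCC(=O)N(C)OC | intermediate
7 | (4E,8E)-N-methoxy-N,5,9-trimethyl-10-oxodeca-4,8-dienamide (not isolated) | O=C/C(C)=C/CC/C(C)=C/CCC(=O)N(C)OC | intermediate
8 | (4E,8E)-10-hydroxy-N-methoxy-N,5,9-trimethyldeca-4,8-dienamide | OC/C(C)=C/CC/C(C)=C/CCC(=O)N(C)OC | intermediate
9 | (4E,8S,9S)-8,9-epoxy-10-hydroxy-N-methoxy-N,5,9-trimethyldec-4-enamide | OC[C@]1(C)O[C@H]1CC/C(C)=C/CCC(=O)N(C)OC | intermediate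
10 | (4E,8S,9S)-10-(tert-butyldiphenylsilyloxy)-8,9-epoxy-N-methoxy-N,5,9-trimethyldec-4-enamide | CC(C)(C)[Si](c1ccccc1)(c1ccccc1)OC[C@]2(C)O[C@H]2CC/C(C)=C/CCC(=O)N(C)OC | intermediate
11 | vinylmagnesium bromide | C=C[Mg]Br | starting material
12 | (6E,10S,11S)-12-(tert-butyldiphenylsilyloxy)-10,11-epoxy-7,11-dimethyldodeca-1,6-dien-3-one | CC(C)(C)[Si](c1ccccc1)(c1ccccc1)OC[C@]2(C)O[C@H]2CC/C(C)=C/CCC(=O)C=C | intermediate
13 | (2Z,6E,10S,11S)-12-(tert-butyldiphenylsilyloxy)-10,11-epoxy-7,11-dimethyl-3-(triethylsilyloxy)dodeca-2,6-diene | CC(C)(C)[Si](c1ccccc1)(c1ccccc1)OC[C@]2(C)O[C@H]2CC/C(C)=C/CC/C(O[Si](CC)(CC)CC)=C/C | intermediate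
14 | 8α-triethylsilyl ether of 15 (not isolated) | CC(C)(C)[Si](c1ccccc1)(c1ccccc1)OC[C@@]1(C)[C@@H]2CCC(=O)[C@H](C)[C@@]2(C)CC[C@@H]1O[Si](CC)(CC)CC | intermediate
15 | (4R,5S,8S,9R,10R)-9-(tert-butyldiphenylsilyloxymethyl)-8-hydroxy-4,5,9-trimethyl-trans-decalin-3-one (8α-OH equatorial, C9 methyl α axial, C4 methyl α equatorial) | CC(C)(C)[Si](c1ccccc1)(c1ccccc1)OC[C@@]1(C)[C@@H]2CCC(=O)[C@H](C)[C@@]2(C)CC[C@@H]1O | intermediate
16 | 8α (equatorial) methanesulfonate of 15 | CC(C)(C)[Si](c1ccccc1)(c1ccccc1)OC[C@@]1(C)[C@@H]2CCC(=O)[C@H](C)[C@@]2(C)CC[C@@H]1OS(C)(=O)=O | intermediate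
17 | 8β (axial) bromide, (4R,5S,8R,9R,10R) (not isolated) | CC(C)(C)[Si](c1ccccc1)(c1ccccc1)OC[C@@]1(C)[C@@H]2CCC(=O)[C@H](C)[C@@]2(C)CC[C@H]1Br | intermediate
18 | (4R,5S,9R,10R)-9-(tert-butyldiphenylsilyloxymethyl)-4,5,9-trimethyl-trans-octal-7-en-3-one | CC(C)(C)[Si](c1ccccc1)(c1ccccc1)OC[C@@]1(C)[C@@H]2CCC(=O)[C@H](C)[C@@]2(C)CC=C1 | intermediate
19 | (4R,5S,9R,10R)-9-(hydroxymethyl)-4,5,9-trimethyl-trans-octal-7-en-3-one | OC[C@@]1(C)[C@@H]2CCC(=O)[C@H](C)[C@@]2(C)CC=C1 | intermediate
20 | (bromomethyl)dimethylsilyl ether of 19 | BrC[Si](C)(C)OC[C@@]1(C)[C@@H]2CCC(=O)[C@H](C)[C@@]2(C)CC=C1 | intermediate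
21 | tricyclic oxasilinane, C8–CH2 axial β | C[Si]3(C)OC[C@@]1(C)[C@@H]2CCC(=O)[C@H](C)[C@@]2(C)CC[C@H]1C3 | intermediate
22 | (4R,5S,8R,9R,10R)-9-(hydroxymethyl)-4,5,8,9-tetramethyl-trans-decalin-3-one (C8 methyl β axial) | OC[C@@]1(C)[C@@H]2CCC(=O)[C@H](C)[C@@]2(C)CC[C@H]1C | intermediate
23 | C11 trifluoromethanesulfonate of 22 | O=S(=O)(OC[C@@]1(C)[C@@H]2CCC(=O)[C@H](C)[C@@]2(C)CC[C@H]1C)C(F)(F)F | intermediate
24 | isofraxidin (7-hydroxy-6,8-dimethoxycoumarin) | COc1cc2ccc(=O)oc2c(OC)c1O | starting material
25 | CNP0225022.1 | COc1cc2ccc(=O)oc2c(OC)c1OC[C@@]1(C)[C@@H]2CCC(=O)[C@H](C)[C@@]2(C)CC[C@H]1C | target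

**Total step count:** 18.
**Longest linear sequence:** 18 steps (1 to 25).

**Steps most likely to fail**

**Step 10.**
- What may go wrong: O11 slows ionisation at C9. The activated oxirane may then isomerise by hydride shift, the cascade may stop after ring B by proton loss, or the enol silane may be cleaved before the C4–C5 bond forms.
- Fallback: the same two bonds are made through radicals, which the C11 oxygen does not retard. It sets out from 10.
 - MeMgBr gives methyl ketone F1.
 - Wittig ethylidenation (Ph3P=CHCH3) gives epoxy diene F2. Its new alkene may be an isomer mixture, because it only affects the epimerisable C4.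
 - Cp2TiCl (trivalent titanium, made from Cp2TiCl2 and Mn, turned over with Me3SiCl and collidine) opens the oxirane homolytically to the C9 radical.
 - Two 6-endo closures and β-hydride loss then give methylidene decalin F3.
 - Ozonolysis (O3, then Me2S) and equilibration of C4 with DBU return to the route at 15.
- Stereocontrol in this variant: C8 still comes from the Sharpless oxirane, and C9 is set by the chair that puts the larger silyloxymethyl group equatorial.

**Step 18.**
- What may go wrong: substitution at the neopentyl C11 by a phenoxide with two ortho methoxy groups may be slower than ionisation with 1,2-shift or than attack at the sulfur of the triflate.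
- Fallback: the aryl–oxygen bond is formed instead of the alkyl–oxygen bond, so no substitution at C11 is needed. It sets out from 22 and 24.
 - Tf2O and pyridine turn isofraxidin into aryl triflate F6.
 - F6 is coupled with alcohol 22 under zerovalent palladium catalysis (Pd2(dba)3, a bulky di-tert-butylbiarylphosphine, Cs2CO3, toluene, 90 °C). This C–O cross-coupling of a primary alcohol returns to the route at 25.

**Step 15.**
- What may go wrong: the α-silyl radical may be reduced by the stannane before it reaches the hindered C8, or the closure may lose regiocontrol.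
- Fallback: it sets out from 19.
 - A hydroxyl-directed Simmons–Smith reaction (Et2Zn, CH2I2, CH2Cl2) adds CH2 to the β face and gives cyclopropane F4.
 - Hydrogenolysis (H2, PtO2, AcOH) should cleave the more exposed C7–CH2 bond. It reduces the ketone at the same time and gives diol F5.
 - NaOCl in AcOH oxidises only the secondary alcohol and returns to the route at 22.

**Further compounds**
F1 | step 10 | (5E,9S,10S)-11-(tert-butyldiphenylsilyloxy)-9,10-epoxy-6,10-dimethylundec-5-en-2-one | CC(C)(C)[Si](c1ccccc1)(c1ccccc1)OC[C@]2(C)O[C@H]2CC/C(C)=C/CCC(C)=O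
F2 | step 10 | (6E,10S,11S)-12-(tert-butyldiphenylsilyloxy)-10,11-epoxy-3,7,11-trimethyldodeca-2,6-diene (C2=C3 isomer mixture) | CC(C)(C)[Si](c1ccccc1)(c1ccccc1)OC[C@]2(C)O[C@H]2CC/C(C)=C/CCC(C)=CC
F3 | step 10 | 9-(tert-butyldiphenylsilyloxymethyl)-8α-hydroxy-4,5,9-trimethyl-3-methylidene-trans-decalin (C4 epimer mixture) | CC(C)(C)[Si](c1ccccc1)(c1ccccc1)OC[C@@]1(C)[C@@H]2CCC(=C)C(C)[C@@]2(C)CC[C@@H]1O
F4 | step 15 | 9-(hydroxymethyl)-4,5,9-trimethyl-7β,8β-methano-trans-decalin-3-one | OC[C@@]1(C)[C@@H]2CCC(=O)[C@H](C)[C@@]2(C)C[C@H]3C[C@@H]13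
F5 | step 15 | 9-(hydroxymethyl)-4,5,8,9-tetramethyl-trans-decalin-3-ol (C3 epimer mixture) | OC[C@@]1(C)[C@@H]2CCC(O)[C@H](C)[C@@]2(C)CC[C@H]1C
F6 | step 18 | 6,8-dimethoxy-2-oxo-2H-chromen-7-yl trifluoromethanesulfonate | COc1cc2ccc(=O)oc2c(OC)c1OS(=O)(=O)C(F)(F)F
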